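**Retrosynthetic overview**
1. Target 8 (lukianol A) ⇐ tri-O-methyl ether 7 by global demethylation in the last step.
2. Oxazinone ring (formed second) ⇐ trichloromethyl ketone 6: the lactone C–O bond is closed by the ketone enolate oxygen, and the lactone carbonyl carbon is stitched onto a pyrrole C–H from Cl3CCOCl. No pyrrole ester and no N-alkylation are used.
3. Pyrrole ring (formed first) ⇐ two molecules of arylacetaldehyde 1 plus aminoketone 2 in one oxidative three-component annulation, which makes the C3–C4 bond and both C–N bonds and brings the N-phenacyl arm in with the nitrogen.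
4. Ring order: pyrrole, then oxazinone; all three aryl groups come from two commercial anisyl building blocks.

Assumption: the target is planar and has no stereocentre, so there is no enantiomer to control; the route makes the structure exactly as drawn in the SMILES.

**Step 1**
Reactants: 1 2-(4-methoxyphenyl)acetaldehyde (two molecules incorporated, 2.5 equiv used); 2 2-amino-1-(4-methoxyphenyl)ethan-1-one hydrochloride
Product: 5 2-[3,4-bis(4-methoxyphenyl)-1H-pyrrol-1-yl]-1-(4-methoxyphenyl)ethan-1-one, via N-phenacyl aldimine 3 (not isolated), via succinaldehyde monoimine 4 (not isolated)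
Conditions: AgOAc (2.2 equiv), NaOAc (3 equiv), THF, 60 °C, dark
Reagents that add atoms: none
Why: Silver-mediated oxidative amine–aldehyde pyrrole annulation (oxidative enamine coupling followed by Paal–Knorr closure): the enamine tautomer of 3 is oxidised by monovalent silver and joins a second aldehyde unit at the benzylic carbons to give 4, which cyclodehydrates to the aromatic pyrrole, while slow release of the free aminoketone from its poorly soluble hydrochloride into excess aldehyde suppresses self-condensation; no stereocentre survives.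

**Step 2**
Reactants: 5 2-[3,4-bis(4-methoxyphenyl)-1H-pyrrol-1-yl]-1-(4-methoxyphenyl)ethan-1-one
Product: 6 2,2,2-trichloro-1-{3,4-bis(4-methoxyphenyl)-1-[2-(4-methoxyphenyl)-2-oxoethyl]-1H-pyrrol-2-yl}ethan-1-one
Conditions: Cl3CCOCl (2 equiv), ClCH2CH2Cl, 0 °C to 60 °C
Reagents that add atoms: trichloroacetyl chloride, ClC(=O)C(Cl)(Cl)Cl
Why: Uncatalysed Friedel–Crafts-type trichloroacetylation of an electron-rich pyrrole goes to the free α-position (C2 and C5 are equivalent by symmetry), and the first acyl group deactivates the ring against a second acylation; no stereocentre is formed.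

**Step 3**
Reactants: 6 2,2,2-trichloro-1-{3,4-bis(4-methoxyphenyl)-1-[2-(4-methoxyphenyl)-2-oxoethyl]-1H-pyrrol-2-yl}ethan-1-one
Product: 7 3,7,8-tris(4-methoxyphenyl)-1H-pyrrolo[2,1-c][1,4]oxazin-1-one
Conditions: DBU (0.5 equiv), 4 Å MS, MeCN, 0 °C to rt
Reagents that add atoms: none
Why: Proposed new method: an intramolecular haloform-type acyl substitution in which the DBU-generated enolate of the phenacyl ketone attacks the very electrophilic trichloromethyl ketone through oxygen (six-membered closure, whereas C-attack would need a four-membered ring), the CCl3 anion leaves and is protonated to CHCl3 so that DBU is regenerated, and the conjugated enol lactone results without any stereocentre; the closest known reaction types are the base-mediated alcoholysis of 2-(trichloroacetyl)pyrroles to pyrrole-2-carboxylic esters and the Ac2O-mediated enol-lactonisation of N-phenacylpyrrole-2-carboxylic acids.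

**Step 4**
Reactants: 7 3,7,8-tris(4-methoxyphenyl)-1H-pyrrolo[2,1-c][1,4]oxazin-1-one
Product: 8 3,7,8-tris(4-hydroxyphenyl)-1H-pyrrolo[2,1-c][1,4]oxazin-1-one (lukianol A)
Conditions: BBr3 (8 equiv), CH2Cl2, −78 °C to rt; then H2O, 0 °C
Reagents that add atoms: none
Why: Lewis-acid cleavage of aryl methyl ethers (BBr3 demethylation) frees the three phenols, and the conjugated enol lactone and the pyrrole are expected to tolerate BBr3 at low temperature; no stereocentre is involved.

**Compound list**
1 | 2-(4-methoxyphenyl)acetaldehyde (commercial, used freshly distilled) | COc1ccc(CC=O)cc1 | starting material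
2 | 2-amino-1-(4-methoxyphenyl)ethan-1-one hydrochloride (commercial) | Cl.NCC(=O)c1ccc(OC)cc1 | starting material
3 | (E)-1-(4-methoxyphenyl)-2-{[2-(4-methoxyphenyl)ethylidene]amino}ethan-1-one (N-phenacyl aldimine, in equilibrium with its enamine tautomer) | COc1ccc(C/C=N/CC(=O)c2ccc(OC)cc2)cc1 | intermediate
4 | 2,3-bis(4-methoxyphenyl)-4-{[2-(4-methoxyphenyl)-2-oxoethyl]imino}butanal (succinaldehyde monoimine, mixture of diastereomers, both stereocentres lost on aromatisation) | COc1ccc(cc1)C(C=O)C(C=NCC(=O)c1ccc(OC)cc1)c1ccc(OC)cc1 | intermediate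
5 | 2-[3,4-bis(4-methoxyphenyl)-1H-pyrrol-1-yl]-1-(4-methoxyphenyl)ethan-1-one | COc1ccc(cc1)C(=O)Cn1cc(-c2ccc(OC)cc2)c(-c2ccc(OC)cc2)c1 | intermediate
6 | 2,2,2-trichloro-1-{3,4-bis(4-methoxyphenyl)-1-[2-(4-methoxyphenyl)-2-oxoethyl]-1H-pyrrol-2-yl}ethan-1-one | COc1ccc(cc1)C(=O)Cn1cc(-c2ccc(OC)cc2)c(-c2ccc(OC)cc2)c1C(=O)C(Cl)(Cl)Cl | intermediate
7 | 3,7,8-tris(4-methoxyphenyl)-1H-pyrrolo[2,1-c][1,4]oxazin-1-one (lukianol A trimethyl ether) | O=c1oc(-c2ccc(OC)cc2)cn2cc(-c3ccc(OC)cc3)c(-c3ccc(OC)cc3)c12 | intermediate
8 | 3,7,8-tris(4-hydroxyphenyl)-1H-pyrrolo[2,1-c][1,4]oxazin-1-one (lukianol A, achiral) | O=c1oc(-c2ccc(O)cc2)cn2cc(-c3ccc(O)cc3)c(-c3ccc(O)cc3)c12 | target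

**Totals**
Total step count: 4. Longest linear sequence: 4 steps (1 and 2 → 5 → 6 → 7 → 8).

**Three steps most likely to fail, with fallbacks**

Risk at step 1: the free α-aminoketone may self-condense to a dihydropyrazine, or its enamine may close onto the ketone in a Knorr sense, before the silver-mediated coupling takes place. The fallback sets out from 2 (with 1) and comes back at 5. Compound 2 is reduced with NaBH4 in MeOH at 0 °C (basic work-up) to racemic 2-amino-1-(4-methoxyphenyl)ethan-1-ol F1, an amine that can do neither side reaction. The same AgOAc/NaOAc coupling with 1 in THF at 60 °C then gives racemic 2-[3,4-bis(4-methoxyphenyl)-1H-pyrrol-1-yl]-1-(4-methoxyphenyl)ethan-1-ol F2. Dess–Martin periodinane (NaHCO3, CH2Cl2, rt) oxidises the benzylic alcohol to 5, which erases the racemic carbinol centre.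

Risk at step 2: the α-position lies between the N-phenacyl arm and an aryl group, so trichloroacetylation may be sluggish or acid may degrade the pyrrole. The fallback sets out from 5 and comes back at 7, bypassing 6. NBS (1.0 equiv, THF, −78 °C) gives 2-[2-bromo-3,4-bis(4-methoxyphenyl)-1H-pyrrol-1-yl]-1-(4-methoxyphenyl)ethan-1-one F3. A palladium-catalysed carbonylative enol-lactonisation (Pd(OAc)2, Xantphos, CO 1 atm, Et3N, toluene, 100 °C) then delivers 7 directly: after oxidative addition of the C–Br bond to zerovalent palladium, CO is inserted and the acyl group passes to the ketone enol oxygen.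

Risk at step 3: the enolate may be too weak a nucleophile, or adventitious water may win, so that the trichloromethyl ketone is merely hydrolysed. The fallback sets out from 6 and comes back at 7. Aqueous NaOH in THF at rt performs the ordinary haloform cleavage to 3,4-bis(4-methoxyphenyl)-1-[2-(4-methoxyphenyl)-2-oxoethyl]-1H-pyrrole-2-carboxylic acid F4. This acid is closed by the classical mixed-anhydride enol-lactonisation (Ac2O, NaOAc, 120 °C) to 7.

**Further compounds**
F1 | step 1 | racemic 2-amino-1-(4-methoxyphenyl)ethan-1-ol | NCC(O)c1ccc(OC)cc1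
F2 | step 1 | racemic 2-[3,4-bis(4-methoxyphenyl)-1H-pyrrol-1-yl]-1-(4-methoxyphenyl)ethan-1-ol | COc1ccc(cc1)C(O)Cn1cc(-c2ccc(OC)cc2)c(-c2ccc(OC)cc2)c1
F3 | step 2 | 2-[2-bromo-3,4-bis(4-methoxyphenyl)-1H-pyrrol-1-yl]-1-(4-methoxyphenyl)ethan-1-one | COc1ccc(cc1)C(=O)Cn1cc(-c2ccc(OC)cc2)c(-c2ccc(OC)cc2)c1Br
F4 | step 3 | 3,4-bis(4-methoxyphenyl)-1-[2-(4-methoxyphenyl)-2-oxoethyl]-1H-pyrrole-2-carboxylic acid | COc1ccc(cc1)C(=O)Cn1cc(-c2ccc(OC)cc2)c(-c2ccc(OC)cc2)c1C(=O)O
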